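**Retrosynthetic overview**
1. The target is traced back, through oxidation of the C11 alcohol, desilylation, acetylation and 1,2-reduction, to the 2-acetoxy-4-formyl-2,3-dihydrofuran 9. This acid-tolerant vinylogous formate comes from the γ-alkoxy-γ-lactone 4 by aminomethylenation, DIBAL 1,3-carbonyl transposition and acetal-to-acetate exchange.
2. Lactone 4 is cut between the methyl-bearing quaternary decalin carbon (C8) and the ring CH of the five-membered oxygen ring (C14). The forward reaction is an iron-hydride reductive olefin–olefin coupling of silylated (−)-drimenol 2 with the (5S)-menthyloxybutenolide 3.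
3. Enabling feature: C8 lies in ring B next to the CH2 C7 and carries only a methyl besides its ring bonds, so it can be formed as a planar tertiary radical from the C7=C8 alkene, with its β face blocked by the axial C10 methyl. C14 lies between the acetal carbon C15 and C13, and C13's other ring neighbour C16 can be held at the carboxyl level as a lactone carbonyl, so C14 is the β-carbon of a butenolide whose face is steered by the C15 alkoxy group.
4. Ring order: rings A and B come intact from drimenol. The oxygen ring enters as the butenolide in the key step and is then re-tailored (lactone C=O becomes the enol-ether CH C16; the new carbon C12 is added on C13).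

Key step: step 2

Remark: positions are numbered as in spongian diterpenes (C8 quaternary methyl-bearing decalin carbon, C9 its CH neighbour carrying C11, C14 ring CH of the oxygen ring, C15 acetal carbon, C13=C16 enol ether, C12 exocyclic CH2); 1 and 3 are assumed to be commercially available.

**Step 1**
Reactants: 1 (−)-drimenol
Product: 2 drimenol tert-butyldiphenylsilyl ether
Conditions: TBDPSCl, imidazole, DMF, rt
Reagents that add atoms: tert-butyl(chloro)diphenylsilane, CC(C)(C)[Si](Cl)(c1ccccc1)c1ccccc1
Why: Standard silylation of the only hydroxyl group; the TBDPS ether is chosen because it should outlast the aqueous acid of step 5, and no stereocentre is touched.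

**Step 2**
Reactants: 2 drimenol tert-butyldiphenylsilyl ether; 3 (5S)-5-[(1S,2R,5S)-menthyloxy]furan-2(5H)-one (3 equiv)
Product: 4 (4R,5S)-5-menthyloxy-4-(drimanyl)dihydrofuran-2(3H)-one (4,5-trans; C8 methyl β-axial, new C8–C14 bond α-equatorial)
Conditions: Fe(acac)3 (1 equiv), PhSiH3, EtOH/ethylene glycol, 60 °C
Reagents that add atoms: none
Why: An iron hydride formed from Fe(acac)3 and PhSiH3 transfers a hydrogen atom to C7 of the trisubstituted C7=C8 alkene, and the resulting planar tertiary C8 radical adds to the β-carbon (C14) of the butenolide; the α-lactone radical is then reduced by Fe(II) and protonated by ethanol. The closest known reaction types are the iron-mediated reductive cross-coupling of trisubstituted donor olefins with β-substituted cyclic acceptors to give quaternary carbons, and the addition of tertiary radicals to 5-alkoxybutenolides anti to the alkoxy group. No ring is closed in this step: both decalin rings come from 1 and the five-membered ring from 3. The quaternary centre C8 is set by substrate control, because the axial C10 methyl shields the β lobe of the radical, so the bond should form equatorially on the α face and leave the C8 methyl axial; C14 is set by reagent control, the radical entering anti to the menthyloxy group on the adjacent acetal carbon of the (5S)-butenolide. Because C8 is sp2 in the precursor, any Δ8(12) isomer or C8-epimeric material would pass through the same radical and converge on the one configuration. The step needs Markovnikov hydrogen delivery (secured by the trisubstituted alkene), β-regioselective addition (secured by the lactone carbonyl) and radical capture by the acceptor faster than by a second hydrogen atom (secured by the excess of 3).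

**Step 3**
Reactants: 4 trans-lactone
Product: 5 (E)-3-(dimethylaminomethylene) lactone
Conditions: t-BuOCH(NMe2)2, toluene, 90 °C
Reagents that add atoms: tert-butoxybis(dimethylamino)methane (Bredereck's reagent), CN(C)C(OC(C)(C)C)N(C)C
Why: Aminomethylenation with Bredereck's reagent at the only enolisable position (C13) installs the one-carbon unit C12 as a vinylogous carbamate; the alkene geometry is of no consequence and no stereocentre is affected.

**Step 4**
Reactants: 5 enamino lactone
Product: 7 2-menthyloxy-3-(drimanyl)-2,3-dihydrofuran-4-carbaldehyde (2,3-trans), via enamino lactol 6 (not isolated)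
Conditions: DIBAL, CH2Cl2, −78 °C; then 1 M aq. HCl, THF, 0 °C
Reagents that add atoms: water, O
Why: DIBAL 1,2-reduction of the vinylogous carbamate carbonyl (C16) gives the lactolate, which on acid work-up loses the C16 oxygen with enamine assistance and is hydrolysed at C12 to the aldehyde (a 1,3-carbonyl transposition of the Stork–Danheiser type), so the ring is stored as an acid-tolerant vinylogous formate.

**Step 5**
Reactants: 7 menthyl acetal aldehyde
Product: 8 2-hydroxy-3-(drimanyl)-2,3-dihydrofuran-4-carbaldehyde (equilibrating anomers)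
Conditions: 2 M aq. HCl, THF, 40 °C
Reagents that add atoms: water, O
Why: Acid hydrolysis of the menthyl acetal is placed here because the enol ether is deactivated by conjugation with the C12 formyl group (push–pull alkene), which should disfavour ring protonation and aromatisation to a furan.

**Step 6**
Reactants: 8 lactol
Product: 9 2-acetoxy-3-(drimanyl)-2,3-dihydrofuran-4-carbaldehyde (2,3-trans)
Conditions: Ac2O, pyridine, DMAP (cat.), CH2Cl2, 0 °C
Reagents that add atoms: acetic anhydride, CC(=O)OC(C)=O
Why: DMAP-catalysed O-acetylation of the lactol; the anomers interconvert and the acetate should settle trans to the bulky C14 substituent, which sets C15 as required.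

**Step 7**
Reactants: 9 acetoxy aldehyde
Product: 10 [2-acetoxy-3-(drimanyl)-2,3-dihydrofuran-4-yl]methanol
Conditions: NaBH4, CeCl3·7H2O, MeOH/THF, −78 °C; aq. NaHCO3 quench
Reagents that add atoms: none
Why: Luche 1,2-reduction of the conjugated aldehyde at low temperature, under which the acetal acetate and the silyl ether should not be touched.

**Step 8**
Reactants: 10 allylic alcohol
Product: 11 C11-silylated diacetate
Conditions: Ac2O, Et3N, DMAP (cat.), CH2Cl2, 0 °C
Reagents that add atoms: acetic anhydride, CC(=O)OC(C)=O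
Why: Standard acetylation of the primary allylic alcohol under basic, non-ionising conditions that the 2-acetoxy-2,3-dihydrofuran should tolerate.

**Step 9**
Reactants: 11 C11-silylated diacetate
Product: 12 C11 alcohol diacetate
Conditions: HF·pyridine, pyridine, THF, 0 °C to rt
Reagents that add atoms: none
Why: Fluoride cleavage of the Si–O bond with pyridine-buffered HF·pyridine, conditions that enol ethers of the glycal type and acetates normally tolerate.

**Step 10**
Reactants: 12 C11 alcohol diacetate
Product: 13 target
Conditions: Dess–Martin periodinane, pyridine, CH2Cl2, 0 °C to rt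
Reagents that add atoms: none
Why: Dess–Martin oxidation of the neopentyl-type primary alcohol under pyridine buffering should give the aldehyde without acid that would ionise the acetal acetate, and the equatorial formyl group at C9 is the stable epimer.

**Compound list**
1 | (−)-drimenol, [(1S,4aS,8aS)-2,5,5,8a-tetramethyl-1,4,4a,5,6,7,8,8a-octahydronaphthalen-1-yl]methanol | CC1=CC[C@H]2C(C)(C)CCC[C@]2(C)[C@H]1CO | starting material
2 | drimenol tert-butyldiphenylsilyl ether | CC1=CC[C@H]2C(C)(C)CCC[C@]2(C)[C@H]1CO[Si](c1ccccc1)(c1ccccc1)C(C)(C)C | intermediate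
3 | (5S)-5-[(1S,2R,5S)-menthyloxy]furan-2(5H)-one | O=C1C=C[C@@H](O[C@H]2C[C@@H](C)CC[C@@H]2C(C)C)O1 | starting material
4 | (4R,5S)-5-menthyloxy-4-(drimanyl)dihydrofuran-2(3H)-one; lactone 4,5-trans; C8 methyl β, C8–C14 bond α; C11 as CH2OTBDPS | C1C(=O)O[C@H](O[C@H]3C[C@@H](C)CC[C@@H]3C(C)C)[C@H]1[C@]1(C)CC[C@H]2C(C)(C)CCC[C@]2(C)[C@H]1CO[Si](c1ccccc1)(c1ccccc1)C(C)(C)C | intermediate
5 | (E)-3-(dimethylaminomethylene) derivative of lactone 4 | CN(C)/C=C1/C(=O)O[C@H](O[C@H]3C[C@@H](C)CC[C@@H]3C(C)C)[C@H]1[C@]1(C)CC[C@H]2C(C)(C)CCC[C@]2(C)[C@H]1CO[Si](c1ccccc1)(c1ccccc1)C(C)(C)C | intermediate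
6 | enamino lactol (lactone C=O of 5 reduced to CH–OH, either configuration; present as its aluminium alkoxide) | CN(C)/C=C1/C(O)O[C@H](O[C@H]3C[C@@H](C)CC[C@@H]3C(C)C)[C@H]1[C@]1(C)CC[C@H]2C(C)(C)CCC[C@]2(C)[C@H]1CO[Si](c1ccccc1)(c1ccccc1)C(C)(C)C | intermediate (not isolated)
7 | 2-menthyloxy-3-(drimanyl)-2,3-dihydrofuran-4-carbaldehyde, 2,3-trans | O=CC1=CO[C@H](O[C@H]3C[C@@H](C)CC[C@@H]3C(C)C)[C@H]1[C@]1(C)CC[C@H]2C(C)(C)CCC[C@]2(C)[C@H]1CO[Si](c1ccccc1)(c1ccccc1)C(C)(C)C | intermediate
8 | 2-hydroxy-3-(drimanyl)-2,3-dihydrofuran-4-carbaldehyde (drawn as the 2,3-trans anomer; anomers interconvert) | O=CC1=CO[C@H](O)[C@H]1[C@]1(C)CC[C@H]2C(C)(C)CCC[C@]2(C)[C@H]1CO[Si](c1ccccc1)(c1ccccc1)C(C)(C)C | intermediate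
9 | 2-acetoxy-3-(drimanyl)-2,3-dihydrofuran-4-carbaldehyde, 2,3-trans | O=CC1=CO[C@H](OC(C)=O)[C@H]1[C@]1(C)CC[C@H]2C(C)(C)CCC[C@]2(C)[C@H]1CO[Si](c1ccccc1)(c1ccccc1)C(C)(C)C | intermediate
10 | [2-acetoxy-3-(drimanyl)-2,3-dihydrofuran-4-yl]methanol, 2,3-trans | OCC1=CO[C@H](OC(C)=O)[C@H]1[C@]1(C)CC[C@H]2C(C)(C)CCC[C@]2(C)[C@H]1CO[Si](c1ccccc1)(c1ccccc1)C(C)(C)C | intermediate
11 | target skeleton with C11 as CH2OTBDPS (both acetates in place) | CC(=O)OCC1=CO[C@H](OC(C)=O)[C@H]1[C@]1(C)CC[C@H]2C(C)(C)CCC[C@]2(C)[C@H]1CO[Si](c1ccccc1)(c1ccccc1)C(C)(C)C | intermediate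
12 | target skeleton with C11 as CH2OH | CC(=O)OCC1=CO[C@H](OC(C)=O)[C@H]1[C@]1(C)CC[C@H]2C(C)(C)CCC[C@]2(C)[C@H]1CO | intermediate
13 | CNP0170308.1 | CC(=O)OCC1=CO[C@H](OC(C)=O)[C@H]1[C@]1(C)CC[C@H]2C(C)(C)CCC[C@]2(C)[C@H]1C=O | target

**Step count and risks**
Total steps: 10. Longest linear sequence: 10 steps (1 to 13); 3 enters at step 2.

Steps most likely to fail, in order of risk:

Step 2. Hydrogen-atom transfer to the hindered tertiary radical, or iron-hydride reduction of the butenolide, may outrun carbon–carbon bond formation, and the α-face preference at C8 may erode next to the bulky silyloxymethyl group. The fallback sets out from 2. Mukaiyama hydration (Mn(dpm)3, PhSiH3, O2, i-PrOH) should give the tertiary alcohol 8-hydroxydrimanyl silyl ether F1 (either C8 epimer serves). Acylation with methyl chlorooxoacetate (Et3N, DMAP) should give the methyl oxalate F2, and CsOH hydrolysis the caesium oxalate F3. Visible-light photoredox decarboxylation (Ir[dF(CF3)ppy]2(dtbbpy)PF6, blue LEDs, DME/DMF, H2O) in the presence of 3 generates the same C8 radical without any metal hydride and should return to the route at 4.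

Step 5. In hot aqueous acid the liberated lactol may open to its chain tautomer, in which C14 is α to a free aldehyde and can epimerise, and the silyl ether may be partly lost. The fallback sets out from 4 and moves the acetal cleavage to the saturated lactone stage. Aqueous HCl/dioxane should give the γ-hydroxy lactone F4, and TBSCl/imidazole the silyl acetal lactone F5. Bredereck's reagent should then give the enamino lactone F6, and DIBAL followed by a buffered acid work-up should pass through the enamino lactol F7 to the silyloxy dihydrofuran aldehyde F8. Cold pyridine-buffered HF·pyridine followed by Ac2O in the same flask should unmask and acetylate the lactol without prolonged exposure to acid, returning to the route at 9.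

Step 9. Acid-promoted loss of acetic acid from the 2-acetoxy-2,3-dihydrofuran (aromatisation to a furan) or acetyl migration may occur during desilylation of the finished ring. The fallback sets out from 9, where the ring is still a robust vinylogous formate. HF·pyridine should give the hydroxy aldehyde F9, and Dess–Martin oxidation the dialdehyde F10. A Luche reduction in methanol at −78 °C should reduce only the conjugated aldehyde, the doubly neopentyl C11 aldehyde being hindered and masked as its hemiacetal, to give the allylic alcohol F11. Acetylation (Ac2O, Et3N, DMAP) should then return to the route at 13.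

**Further compounds**
F1 | step 2 | 8-hydroxydrimanyl silyl ether (8α-OH drawn) | O[C@]1(C)CC[C@H]2C(C)(C)CCC[C@]2(C)[C@H]1CO[Si](c1ccccc1)(c1ccccc1)C(C)(C)C
F2 | step 2 | methyl oxalate of F1 | COC(=O)C(=O)O[C@]1(C)CC[C@H]2C(C)(C)CCC[C@]2(C)[C@H]1CO[Si](c1ccccc1)(c1ccccc1)C(C)(C)C
F3 | step 2 | caesium oxalate of F1 | [Cs+].[O-]C(=O)C(=O)O[C@]1(C)CC[C@H]2C(C)(C)CCC[C@]2(C)[C@H]1CO[Si](c1ccccc1)(c1ccccc1)C(C)(C)C
F4 | step 5 | γ-hydroxy lactone (4,5-trans anomer drawn) | C1C(=O)O[C@H](O)[C@H]1[C@]1(C)CC[C@H]2C(C)(C)CCC[C@]2(C)[C@H]1CO[Si](c1ccccc1)(c1ccccc1)C(C)(C)C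
F5 | step 5 | γ-(tert-butyldimethylsilyloxy) lactone, 4,5-trans | C1C(=O)O[C@H](O[Si](C)(C)C(C)(C)C)[C@H]1[C@]1(C)CC[C@H]2C(C)(C)CCC[C@]2(C)[C@H]1CO[Si](c1ccccc1)(c1ccccc1)C(C)(C)C
F6 | step 5 | (E)-enamino lactone of F5 | CN(C)/C=C1/C(=O)O[C@H](O[Si](C)(C)C(C)(C)C)[C@H]1[C@]1(C)CC[C@H]2C(C)(C)CCC[C@]2(C)[C@H]1CO[Si](c1ccccc1)(c1ccccc1)C(C)(C)C
F7 | step 5 | enamino lactol of F6 (not isolated) | CN(C)/C=C1/C(O)O[C@H](O[Si](C)(C)C(C)(C)C)[C@H]1[C@]1(C)CC[C@H]2C(C)(C)CCC[C@]2(C)[C@H]1CO[Si](c1ccccc1)(c1ccccc1)C(C)(C)C
F8 | step 5 | 2-(tert-butyldimethylsilyloxy)-3-(drimanyl)-2,3-dihydrofuran-4-carbaldehyde | O=CC1=CO[C@H](O[Si](C)(C)C(C)(C)C)[C@H]1[C@]1(C)CC[C@H]2C(C)(C)CCC[C@]2(C)[C@H]1CO[Si](c1ccccc1)(c1ccccc1)C(C)(C)C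
F9 | step 9 | 2-acetoxy-4-formyl dihydrofuran with C11 as CH2OH | O=CC1=CO[C@H](OC(C)=O)[C@H]1[C@]1(C)CC[C@H]2C(C)(C)CCC[C@]2(C)[C@H]1CO
F10 | step 9 | 2-acetoxy-4-formyl dihydrofuran with C11 as CHO (dialdehyde) | O=CC1=CO[C@H](OC(C)=O)[C@H]1[C@]1(C)CC[C@H]2C(C)(C)CCC[C@]2(C)[C@H]1C=O
F11 | step 9 | 2-acetoxy-4-(hydroxymethyl) dihydrofuran with C11 as CHO | OCC1=CO[C@H](OC(C)=O)[C@H]1[C@]1(C)CC[C@H]2C(C)(C)CCC[C@]2(C)[C@H]1C=O
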